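**Retrosynthetic overview**
- Target ⇐ its tris(methoxymethyl) ether by acid methanolysis (ring A = phloroglucinol ring, ring B = resorcinol ring, ring C = pyranone, ring D = dimethylpyran).
- Key disconnection: ring C (O1–C2 bond and the C2 carbon) and ring D (C–C bond to C3' and the ring O–C bond) are opened together, back to an acyclic 2-hydroxydeoxybenzoin 2'-O-(2-methylbut-3-yn-2-yl) ether plus a one-carbon unit.
- That ether ⇐ 3-chloro-3-methylbut-1-yne + a deoxybenzoin whose only free, unchelated phenol is 2'-OH. This fixes which oxygen enters ring D, and the blocked C1' sends the Claisen shift to C3'.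
- Deoxybenzoin ⇐ phloroglucinol (ring A) + (2,4-dihydroxyphenyl)acetic acid (ring B) by Friedel–Crafts acylation.
- Ring order: A and B are bought; C and then D are closed in the same flask in step 4.

Assumption: the target SMILES contains no stereocentre, so the compound is achiral and no asymmetric step is needed.

**Route**

Step 1
Reactants: 1 phloroglucinol (benzene-1,3,5-triol); 2 (2,4-dihydroxyphenyl)acetic acid
Product: 3 2-(2,4-dihydroxyphenyl)-1-(2,4,6-trihydroxyphenyl)ethan-1-one
Conditions: BF3·OEt2 (neat), 85 °C, 3 h; then aq. NaOAc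
Reagents that add atoms: none
Why: Friedel–Crafts C-acylation of the symmetric, very electron-rich phloroglucinol by the BF3-activated arylacetic acid (or its lactone formed in situ), with water as the only co-product and no regiochemical issue.

Step 2
Reactants: 3 2-(2,4-dihydroxyphenyl)-1-(2,4,6-trihydroxyphenyl)ethan-1-one
Product: 4 2-[2-hydroxy-4-(methoxymethoxy)phenyl]-1-[2-hydroxy-4,6-bis(methoxymethoxy)phenyl]ethan-1-one
Conditions: MOMCl (3.1 equiv), K2CO3 (4 equiv), acetone, 0 °C to rt
Reagents that add atoms: chloromethyl methyl ether, COCCl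
Why: Williamson-type O-alkylation (MOM protection) steered by acidity, sterics and hydrogen bonding: the para-OH and one ortho-OH of ring A and the unhindered 4'-OH react, while the ketone-chelated OH of ring A and the hindered 2'-OH next to the benzylic CH2 are left free.

Step 3
Reactants: 4 2-[2-hydroxy-4-(methoxymethoxy)phenyl]-1-[2-hydroxy-4,6-bis(methoxymethoxy)phenyl]ethan-1-one; 5 3-chloro-3-methylbut-1-yne
Product: 6 1-[2-hydroxy-4,6-bis(methoxymethoxy)phenyl]-2-{4-(methoxymethoxy)-2-[(2-methylbut-3-yn-2-yl)oxy]phenyl}ethan-1-one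
Conditions: K2CO3 (2 equiv), KI (0.2 equiv), CuI (5 mol%), acetone, 56 °C
Reagents that add atoms: none
Why: CuI-catalysed O-propargylation of a phenol by a tertiary propargylic chloride (SN1-type substitution through a copper-bound propargyl/allenyl cation), selective for the 2'-OH because the ring A hydroxyl stays locked in its hydrogen-bonded chelate under K2CO3 in acetone.

Step 4
Reactants: 6 1-[2-hydroxy-4,6-bis(methoxymethoxy)phenyl]-2-{4-(methoxymethoxy)-2-[(2-methylbut-3-yn-2-yl)oxy]phenyl}ethan-1-one
Product: 11 5,7-bis(methoxymethoxy)-3-[5-(methoxymethoxy)-2,2-dimethyl-2H-chromen-8-yl]-4H-chromen-4-one, via enaminone 7 (not isolated), via propargyl ether isoflavone 8 (not isolated), via allenylphenol 9 (not isolated), via ortho-quinone methide 10 (not isolated)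
Conditions: Me2NCH(OMe)2 (1.5 equiv), DMF, 90 °C, 2 h, N2 sweep; then 150 °C, 12 h, same flask
Reagents that add atoms: N,N-dimethylformamide dimethyl acetal, COC(OC)N(C)C
Why: Proposed new method: two known thermal reactions are run as one domino, first aminomethylenation of the deoxybenzoin CH2 and addition–elimination by the chelated phenol (closest known type: DMF-DMA isoflavone annulation) closing ring C at 90 °C with loss of methanol and dimethylamine, then at 150 °C aromatic propargyl Claisen rearrangement to C3' (the only free ortho carbon), enolisation, 1,5-hydrogen shift and oxa-6π electrocyclisation (closest known type: thermal chromene formation from aryl 1,1-dimethylpropargyl ethers) closing ring D, with no stereocentre formed.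

Step 5
Reactants: 11 5,7-bis(methoxymethoxy)-3-[5-(methoxymethoxy)-2,2-dimethyl-2H-chromen-8-yl]-4H-chromen-4-one
Product: 12 sophoraisoflavone A, 5,7-dihydroxy-3-(5-hydroxy-2,2-dimethyl-2H-chromen-8-yl)-4H-chromen-4-one
Conditions: HCl (3 M in MeOH), THF, 40 °C
Reagents that add atoms: none
Why: Acid-catalysed transacetalisation of the three MOM acetals to methanol (released as dimethoxymethane) frees the three phenols, and the chromone and the 2,2-dimethylchromene tolerate dilute methanolic HCl at this temperature.

**Compound list**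
1 | benzene-1,3,5-triol (phloroglucinol) | Oc1cc(O)cc(O)c1 | starting material
2 | (2,4-dihydroxyphenyl)acetic acid | OC(=O)Cc1ccc(O)cc1O | starting material
3 | 2-(2,4-dihydroxyphenyl)-1-(2,4,6-trihydroxyphenyl)ethan-1-one | O=C(Cc1ccc(O)cc1O)c1c(O)cc(O)cc1O | intermediate
4 | 2-[2-hydroxy-4-(methoxymethoxy)phenyl]-1-[2-hydroxy-4,6-bis(methoxymethoxy)phenyl]ethan-1-one | COCOc1ccc(CC(=O)c2c(O)cc(OCOC)cc2OCOC)c(O)c1 | intermediate
5 | 3-chloro-3-methylbut-1-yne | CC(C)(Cl)C#C | starting material
6 | 1-[2-hydroxy-4,6-bis(methoxymethoxy)phenyl]-2-{4-(methoxymethoxy)-2-[(2-methylbut-3-yn-2-yl)oxy]phenyl}ethan-1-one | COCOc1ccc(CC(=O)c2c(O)cc(OCOC)cc2OCOC)c(OC(C)(C)C#C)c1 | intermediate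
7 | enaminone: (2E)-3-(dimethylamino)-1-[2-hydroxy-4,6-bis(methoxymethoxy)phenyl]-2-{4-(methoxymethoxy)-2-[(2-methylbut-3-yn-2-yl)oxy]phenyl}prop-2-en-1-one | CN(C)/C=C(\c1ccc(OCOC)cc1OC(C)(C)C#C)C(=O)c1c(O)cc(OCOC)cc1OCOC | intermediate
8 | propargyl ether isoflavone: 5,7-bis(methoxymethoxy)-3-{4-(methoxymethoxy)-2-[(2-methylbut-3-yn-2-yl)oxy]phenyl}-4H-chromen-4-one | COCOc1ccc(-c2coc3cc(OCOC)cc(OCOC)c3c2=O)c(OC(C)(C)C#C)c1 | intermediate
9 | allenylphenol: 3-[2-hydroxy-4-(methoxymethoxy)-3-(3-methylbuta-1,2-dien-1-yl)phenyl]-5,7-bis(methoxymethoxy)-4H-chromen-4-one | COCOc1ccc(-c2coc3cc(OCOC)cc(OCOC)c3c2=O)c(O)c1C=C=C(C)C | intermediate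
10 | ortho-quinone methide: 5,7-bis(methoxymethoxy)-3-[(5Z)-4-(methoxymethoxy)-5-(3-methylbut-2-en-1-ylidene)-6-oxocyclohexa-1,3-dien-1-yl]-4H-chromen-4-one | O=C1/C(=C\C=C(C)C)C(OCOC)=CC=C1-c1coc2cc(OCOC)cc(OCOC)c2c1=O | intermediate
11 | 5,7-bis(methoxymethoxy)-3-[5-(methoxymethoxy)-2,2-dimethyl-2H-chromen-8-yl]-4H-chromen-4-one | CC1(C)C=Cc2c(OCOC)ccc(-c3coc4cc(OCOC)cc(OCOC)c4c3=O)c2O1 | intermediate
12 | sophoraisoflavone A, 5,7-dihydroxy-3-(5-hydroxy-2,2-dimethyl-2H-chromen-8-yl)-4H-chromen-4-one | CC1(C)C=Cc2c(O)ccc(-c3coc4cc(O)cc(O)c4c3=O)c2O1 | target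

**Totals**
Total step count: 5. Longest linear sequence: 5 steps (1 or 2 to 12); 5 enters at step 3.

**Steps most likely to fail**

Step 2 is the weakest step. It needs three of five phenols to be protected, and the 4'-OH and 2'-OH of ring B differ only in hindrance and hydrogen bonding, so isomeric or over-alkylated ethers may form. The fallback sets out from 3 and comes back at 12. Ring C is closed first with BF3·OEt2, DMF and MeSO2Cl at 80 °C to give 2'-hydroxygenistein F1. Here the 5-OH is chelated and the 2'-OH lies against the chromone, so only 7-OH and 4'-OH are unhindered. Two equivalents of chloromethyl methyl ether with K2CO3 in acetone give the 7,4'-bis(methoxymethyl) ether F2. Propargylation of the 2'-OH with 5 (K2CO3, KI, CuI, acetone) gives the 2'-propargyl ether F3. Heating in N,N-diethylaniline at 190 °C gives the chromene F4 by Claisen rearrangement, and methanolic HCl gives 12. This trades the domino for a linear sequence in which ring D is closed alone at the end.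

Step 3 may fail because a hindered phenol must be alkylated by a tertiary chloride; elimination of the chloride to the enyne, or alkylation at the benzylic carbon, may win. The fallback sets out from 4 and comes back at 11, and uses no propargyl ether at all. DMF-DMA in THF at 65 °C closes ring C to give the 2'-hydroxyisoflavone F5. Condensation of F5 with 3-methylbut-2-enal (PhB(OH)2 and a little propionic acid in refluxing toluene) then attacks C3', the only free carbon ortho to the free phenol. The resulting ortho-quinone methide closes by oxa-6π electrocyclisation onto the 2'-oxygen to give 11.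

Step 4 is the unprecedented domino. Dimethylamine and methanol released in the first stage may divert the allenylphenol 9 (for example to a benzofuran), or the chromone may suffer during the long heating. The fallback sets out from 6 and comes back at 11, with the two ring closures separated and reversed. Heating 6 alone in 1,2-dichlorobenzene at 180 °C, with no amine present, gives the chromenyl deoxybenzoin F6 (ring D first). F6 is then treated with DMF-DMA in THF at 65 °C, well below any temperature that stresses the chromene, to close ring C and give 11.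

**Further compounds**
F1 | step 2 | 3-(2,4-dihydroxyphenyl)-5,7-dihydroxy-4H-chromen-4-one (2'-hydroxygenistein) | O=c1c(-c2ccc(O)cc2O)coc2cc(O)cc(O)c12
F2 | step 2 | 5-hydroxy-3-[2-hydroxy-4-(methoxymethoxy)phenyl]-7-(methoxymethoxy)-4H-chromen-4-one | COCOc1ccc(-c2coc3cc(OCOC)cc(O)c3c2=O)c(O)c1
F3 | step 2 | 5-hydroxy-7-(methoxymethoxy)-3-{4-(methoxymethoxy)-2-[(2-methylbut-3-yn-2-yl)oxy]phenyl}-4H-chromen-4-one | COCOc1ccc(-c2coc3cc(OCOC)cc(O)c3c2=O)c(OC(C)(C)C#C)c1
F4 | step 2 | 5-hydroxy-7-(methoxymethoxy)-3-[5-(methoxymethoxy)-2,2-dimethyl-2H-chromen-8-yl]-4H-chromen-4-one | CC1(C)C=Cc2c(OCOC)ccc(-c3coc4cc(OCOC)cc(O)c4c3=O)c2O1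
F5 | step 3 | 3-[2-hydroxy-4-(methoxymethoxy)phenyl]-5,7-bis(methoxymethoxy)-4H-chromen-4-one | COCOc1ccc(-c2coc3cc(OCOC)cc(OCOC)c3c2=O)c(O)c1
F6 | step 4 | 1-[2-hydroxy-4,6-bis(methoxymethoxy)phenyl]-2-[5-(methoxymethoxy)-2,2-dimethyl-2H-chromen-8-yl]ethan-1-one | CC1(C)C=Cc2c(OCOC)ccc(CC(=O)c3c(O)cc(OCOC)cc3OCOC)c2O1
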